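At early times the maple run, which is the asked flask followed so far, held 20.9% target at 2.50 h; after that its target fell, and from 8.00 h on its substrate readings stayed level within their scatter.

| flask | substrate | reagent in the second phase | temperature | remark | time | volume of the second phase over the first |
|---|---|---|---|---|---|---|
| maple | 0.80 M | 0.88 M | 60 °C | the very flask that is asked about, followed so far |  |  |
| larch | 1.6 M | 0.88 M | 45 °C | run made earlier |  |  |
| flask | 0.80 M | 0.880 M | 60 °C |  | 2.5 d | 0.50 |

maple run (percent of the substrate charged)

| time / h | target / % | substrate / % |
|---|---|---|
| 2.50 | 20.9 | 43.8 |
| 8.00 | 14.2 | 35.9 |
| 15.0 | 14.5 | 35.5 |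
| 20.0 | 11.8 | 37.5 |
| 30.0 | 12.4 | 33.9 |
| 40.0 | 10.6 | 34.7 |
| 50.0 | 8.9 | 37.2 |

larch run (percent of the substrate charged)

| time / d | target / % | substrate / % |
|---|---|---|
| 0.250 | 22.5 | 62.7 |
| 0.833 | 21.3 | 60.5 |
| 1.25 | 18.6 | 60.2 |
| 2.00 | 20.5 | 62.6 |
| 4.00 | 14.0 | 62.5 |
| 5.00 | 16.1 | 62.6 |

(each reading ± 1 percentage point)

- amber: at 2.5 d add substrate, 50.0% of the amount charged, then wait 20 h
- teal: at 2.5 d raise the temperature by 25 K, then wait 20 h
- green: at 2.5 d take out 90% of the target then present, then wait 20 h
- red: change nothing and wait 20 h more

- in the second phase: reagent in the second phase; everything else is in the first
- charges count per volume of the first phase; a concentration in a rate is the amount of a species over the volume of its own phase; every rate counts per litre of the first phase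
- what is taken out of target is counted as made
- the earlier runs hold the two phases in the same ratio of volumes as the flask asked about
- additions bring no volume worth counting

* target, in percent of the substrate first charged, at 2.5 d
* the option that brings most further target ("none" if no option brings more than 2 percentage points) (amber / teal / green / red / none)
* target present, with what was taken out counted in, in percent of the substrate first charged, after amber
* target present, with what was taken out counted in, in percent of the substrate first charged, after teal

I built the flask up one process at a time.

1. First step: substrate plus reagent gives target. The reagent charge of 0.880 M is larger than the substrate charge of 0.80 M, so this step leaves room for converting the substrate completely. Yet in the maple run the substrate stayed near 35.8%, so I took the reagent as the limiting reagent, consumed elsewhere as well.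

2. Second step: target plus reagent gives over-reacted product. The substrate used 0.514 M, which leaves 0.366 M of reagent to destroy target, or 45.8% of the substrate charged. I called what remains the pool: reacted substrate minus over-reacted product, 18.4%. The same balance gives the larch run a pool of 21.3%, and its first target reading was 22.5%.

3. Third step: the last three maple readings average 10.6% target, less than the pool, so I supposed that target exchanges with an unread form. The pool share, target as a fraction of the pool, has the even split of 0.5 as its zero; the maple run reads 0.577.

My reckoning was therefore about 10.6% now and after amber, since amber adds no reagent. Green refills from the unread form and gains up to 4 percentage points. Teal had 7.8 points of room between target and the pool, but I had not read from the runs which way heat moves the share. I named green, with teal as the larger open chance.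

The forecast gave 8.3% now, none as best, 6.7% after amber and 2.6% after teal, holding that “With no reagent, no option makes target.”

The flask gives 10.1% now, 9.83% after amber and 16.8% after teal; teal is best, gaining 6.7 points against 2.6 points for green.

    target ⇌ isomer of the product (K = 0.950, k = 0.0250 h⁻¹, Ea = 121 kJ mol⁻¹, ΔH = −80.0 kJ mol⁻¹)
    reagent in the reaction phase ⇌ reagent in the second phase, rate k2*([reagent in the reaction phase] - [reagent in the second phase]/K2) per volume of the first phase (partition coefficient = 0.580, kL = 0.960 h⁻¹)
    reagent in the reaction phase + target → over-reacted product (k = 3.40 L mol⁻¹ h⁻¹, Ea = 65.0 kJ mol⁻¹)
    substrate + reagent in the reaction phase → target (k = 1.30 L mol⁻¹ h⁻¹, Ea = 58.0 kJ mol⁻¹)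
    (constants at 60 °C)

The unread form is the isomer of the product. The relaxation half-life of target and isomer of the product, both ways together, is 0.563 d, short against 2.5 d. Held against my pool, the flask's target gives a share of 0.549 now, where I read 0.577, and 0.913 after teal, still inside the pool.

A neighbour flask, charged with 2.0 M of substrate and keeping 68% of it, has by the same balance a pool of 19.6%, and my share turns this into 11.3% target. The computed flask gives 10.5%.

The runs are simulated for an exercise, and the scatter is random.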